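**Retrosynthetic overview**
1. The C6–CH3 bond is made last. Me3Al attacks a bicyclic peroxycarbenium ion from the axial direction, and this sets C6.
2. Ring B (the 1,2-dioxane) comes from insertion of O2 into the C3–C6 bond of a lactone-fused tertiary cyclobutanol. This four- to six-membered ring expansion makes C3–O and O–C6.
3. The C6–C7 bond comes from a side-chain Grignard reagent and a lactone-fused cyclobutanone.
4. The cyclobutanone comes from an auxiliary-controlled keteniminium/enol-lactone cycloaddition on α-angelica lactone (sets C3 and C4). The side chain comes from alkyne methylalumination–benzylation (E-alkene) and a Cu-catalysed coupling with a chiral-pool C4 bromide (C8).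
5. Ring order: ring A (γ-lactone, bought), then the cyclobutane, then ring B by expansion of the cyclobutane.

Atom labels: C1 = lactone C=O, C2 = CH2, C3 = CH–OO, C4 = C(CH3)–O(lactone), C5 = ring CH2, C6 = C(CH3)–OO. C7 to C14 run outward along the side chain to the benzylic CH2.

Assumption: the (2S,5S) auxiliary is taken to give the (1R,5R) cyclobutanone. If the sense of induction is the opposite, its commercial (2R,5R) enantiomer is used in the same way.

**Step 1**
Reactants: 1 4-bromobut-1-yne; 2 benzyl chloride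
Product: 4 [(2E)-5-bromo-3-methylpent-2-en-1-yl]benzene, via alkenylalane 3 (not isolated)
Conditions: Me3Al (2 equiv), Cp2ZrCl2 (25 mol %), CH2Cl2, 0 °C to rt; then 2, Pd(PPh3)4 (3 mol %), THF, rt
Reagents that add atoms: trimethylaluminium, C[Al](C)C
Why: Negishi zirconium-catalysed methylalumination adds CH3 and Al syn with Al at the terminus, and the palladium-catalysed cross-coupling of the alkenylalane with benzyl chloride goes with retention, so the E trisubstituted alkene is fixed while the primary bromide stays inert.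

**Step 2**
Reactants: 4 [(2E)-5-bromo-3-methylpent-2-en-1-yl]benzene; 5 (2R)-3-bromo-2-methylpropan-1-ol
Product: 8 (2S,6E)-2,6-dimethyl-8-phenyloct-6-en-1-ol, via homoallyl Grignard reagent 6 (not isolated), via magnesium alkoxide 7 (not isolated)
Conditions: 4, Mg, THF, rt; separately 5, MeMgCl (1.0 equiv), THF, −20 °C; combine, Li2CuCl4 (5 mol %), −20 °C to rt; aq NH4Cl
Reagents that add atoms: none
Why: Copper-catalysed sp3–sp3 Grignard/alkyl bromide coupling (Kochi–Tamura type) in which the hydroxyl is masked in the flask as its magnesium alkoxide; the C8 stereocentre comes untouched from the chiral pool.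

**Step 3**
Reactants: 8 (2S,6E)-2,6-dimethyl-8-phenyloct-6-en-1-ol
Product: 9 [(2E,7S)-8-bromo-3,7-dimethyloct-2-en-1-yl]benzene
Conditions: CBr4, PPh3, CH2Cl2, 0 °C
Reagents that add atoms: carbon tetrabromide, BrC(Br)(Br)Br
Why: Appel reaction of a primary alcohol under neutral conditions that touch neither the alkene nor C8.

**Step 4**
Reactants: 10 acetyl chloride; 11 (2S,5S)-2,5-dimethylpyrrolidine
Product: 12 1-[(2S,5S)-2,5-dimethylpyrrolidin-1-yl]ethan-1-one
Conditions: Et3N, CH2Cl2, 0 °C
Reagents that add atoms: none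
Why: Simple N-acylation that attaches the C2-symmetric auxiliary to the two-carbon unit that becomes C5 and C6.

**Step 5**
Reactants: 12 1-[(2S,5S)-2,5-dimethylpyrrolidin-1-yl]ethan-1-one; 13 α-angelica lactone (5-methylfuran-2(3H)-one)
Product: 16 (1R,5R)-1-methyl-2-oxabicyclo[3.2.0]heptane-3,6-dione, via keteniminium triflate 14 (not isolated), via cyclobutaniminium triflate 15 (not isolated)
Conditions: Tf2O (1.1 equiv), 2,6-di-tert-butyl-4-methylpyridine (1.2 equiv), ClCH2CH2Cl, −20 to 60 °C; then H2O, NaHCO3, rt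
Reagents that add atoms: water, O
Why: Ghosez keteniminium–olefin [2+2] cycloaddition in which the nucleophilic C3 of the enol lactone bonds to the central keteniminium carbon and the ring closes at the oxygen-bearing C4; the fusion can only be cis, and the C2-symmetric pyrrolidine selects the alkene face, which sets C3 and C4.

**Step 6**
Reactants: 9 [(2E,7S)-8-bromo-3,7-dimethyloct-2-en-1-yl]benzene; 16 (1R,5R)-1-methyl-2-oxabicyclo[3.2.0]heptane-3,6-dione
Product: 18 (1R,5S,6S)-6-[(2S,6E)-2,6-dimethyl-8-phenyloct-6-en-1-yl]-6-hydroxy-1-methyl-2-oxabicyclo[3.2.0]heptan-3-one, via Grignard reagent 17 (not isolated)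
Conditions: 9, Mg, THF, rt; LaCl3·2LiCl (1.0 equiv), then 16, THF, −78 °C; aq NH4Cl at −78 °C
Reagents that add atoms: none
Why: Lanthanide-assisted Grignard 1,2-addition, which prefers the strained ketone to the lactone and suppresses enolisation and β-elimination; attack is on the convex face, the C6 carbinol configuration is erased in step 7, and the cold quench prevents acyl migration.

**Step 7**
Reactants: 18 (1R,5S,6S)-6-[(2S,6E)-2,6-dimethyl-8-phenyloct-6-en-1-yl]-6-hydroxy-1-methyl-2-oxabicyclo[3.2.0]heptan-3-one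
Product: 21 (3R,4aR,7aR)-3-[(2S,6E)-2,6-dimethyl-8-phenyloct-6-en-1-yl]-3-methoxy-4a-methyltetrahydro-3H-furo[3,2-c][1,2]dioxin-6(4H)-one, via hydroperoxy ketone 19 (not isolated), via peroxyhemiketal 20 (not isolated)
Conditions: Co(acac)2 (20 mol %), O2 (1 atm), PhMe, 40 °C; then MeOH, PPTS (10 mol %), 3 Å MS, rt
Reagents that add atoms: dioxygen, O=O; methanol, CO
Why: Oxidative cyclobutanol-to-1,2-dioxanol ring expansion (radical, not concerted), in which the cobalt-bound alkoxide gives the C6 alkoxyl radical, strain-driven β-scission breaks C6–C3 on the more substituted side, the C3 radical takes up O2, and only the hydroperoxide cis to the ketone arm can close to the six-membered peroxyhemiketal, so C3–O ends cis-fused before acid and MeOH give the stable peroxyketal.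

**Step 8**
Reactants: 21 (3R,4aR,7aR)-3-[(2S,6E)-2,6-dimethyl-8-phenyloct-6-en-1-yl]-3-methoxy-4a-methyltetrahydro-3H-furo[3,2-c][1,2]dioxin-6(4H)-one
Product: 23 plakortolide G, via peroxycarbenium triflate 22 (not isolated)
Conditions: Me3Al (3 equiv), CH2Cl2, −78 °C, then TMSOTf (1.1 equiv) dropwise, −78 °C; aq Rochelle salt
Reagents that add atoms: trimethylaluminium, C[Al](C)C
Why: Proposed new method: C-methylation of a ketone-derived cyclic peroxycarbenium ion by Me3Al, in which TMSOTf removes the methoxy group and the cation adopts the half-chair with the C4 acyloxy oxygen pseudoaxial and the C4 methyl pseudoequatorial, so that Me3Al, already present, delivers CH3 along the axial, chair-forming trajectory syn to that oxygen (the other face would need a 1,3-diaxial CH3/CH3 contact), giving C6–CH3 cis to the lactone oxygen and the side chain equatorial as in the target; the closest known reaction types are Me3Al methylation of cyclic oxocarbenium ions made from ketals, glycosyl fluorides or α-sulfonyl ethers, and Lewis-acid substitution of peroxyketals by allylsilanes, silyl enol ethers and silanes, and dialkyl peroxides and trioxanes are known to survive Me3Al at −78 °C.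

**Compound list**
1 | 4-bromobut-1-yne | C#CCCBr | starting material
2 | benzyl chloride | ClCc1ccccc1 | starting material
3 | [(1E)-4-bromo-2-methylbut-1-en-1-yl]dimethylalane | C[Al](C)/C=C(\C)CCBr | intermediate
4 | [(2E)-5-bromo-3-methylpent-2-en-1-yl]benzene | C/C(=C\Cc1ccccc1)CCBr | intermediate
5 | (2R)-3-bromo-2-methylpropan-1-ol | BrC[C@H](C)CO | starting material
6 | [(3E)-3-methyl-5-phenylpent-3-en-1-yl]magnesium bromide | C/C(=C\Cc1ccccc1)CC[Mg]Br | intermediate
7 | chloromagnesium (2R)-3-bromo-2-methylpropan-1-olate | BrC[C@H](C)CO[Mg]Cl | intermediate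
8 | (2S,6E)-2,6-dimethyl-8-phenyloct-6-en-1-ol | C/C(=C\Cc1ccccc1)CCC[C@H](C)CO | intermediate
9 | [(2E,7S)-8-bromo-3,7-dimethyloct-2-en-1-yl]benzene | C/C(=C\Cc1ccccc1)CCC[C@H](C)CBr | intermediate
10 | acetyl chloride | CC(=O)Cl | starting material
11 | (2S,5S)-2,5-dimethylpyrrolidine (auxiliary) | C[C@H]1CC[C@H](C)N1 | starting material
12 | 1-[(2S,5S)-2,5-dimethylpyrrolidin-1-yl]ethan-1-one | C[C@H]1CC[C@H](C)N1C(C)=O | intermediate
13 | α-angelica lactone, 5-methylfuran-2(3H)-one | CC1=CCC(=O)O1 | starting material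
14 | (2S,5S)-1-ethenylidene-2,5-dimethylpyrrolidin-1-ium triflate | C[C@H]1CC[C@H](C)[N+]1=C=C.[O-]S(=O)(=O)C(F)(F)F | intermediate
15 | iminium triflate of 16 with the auxiliary (C6=N+) | C[C@H]1CC[C@H](C)[N+]1=C3C[C@@]2(C)OC(=O)C[C@H]23.[O-]S(=O)(=O)C(F)(F)F | intermediate
16 | (1R,5R)-1-methyl-2-oxabicyclo[3.2.0]heptane-3,6-dione (cis-fused) | O=C1C[C@@]2(C)OC(=O)C[C@H]21 | intermediate
17 | [(2S,6E)-2,6-dimethyl-8-phenyloct-6-en-1-yl]magnesium bromide | C/C(=C\Cc1ccccc1)CCC[C@H](C)C[Mg]Br | intermediate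
18 | (1R,5S,6S)-6-[(2S,6E)-2,6-dimethyl-8-phenyloct-6-en-1-yl]-6-hydroxy-1-methyl-2-oxabicyclo[3.2.0]heptan-3-one (side chain exo, OH endo) | C/C(=C\Cc1ccccc1)CCC[C@H](C)C[C@]1(O)C[C@@]2(C)OC(=O)C[C@H]21 | intermediate
19 | (4R,5R)-5-[(4S,8E)-4,8-dimethyl-2-oxo-10-phenyldec-8-en-1-yl]-4-hydroperoxy-5-methyloxolan-2-one | C/C(=C\Cc1ccccc1)CCC[C@H](C)CC(=O)C[C@@]1(C)OC(=O)C[C@H]1OO | intermediate
20 | (3R,4aR,7aR)-3-[(2S,6E)-2,6-dimethyl-8-phenyloct-6-en-1-yl]-3-hydroxy-4a-methyltetrahydro-3H-furo[3,2-c][1,2]dioxin-6(4H)-one (drawn as the axial-OH anomer) | C/C(=C\Cc1ccccc1)CCC[C@H](C)C[C@]1(O)C[C@@]2(C)OC(=O)C[C@H]2OO1 | intermediate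
21 | (3R,4aR,7aR)-3-[(2S,6E)-2,6-dimethyl-8-phenyloct-6-en-1-yl]-3-methoxy-4a-methyltetrahydro-3H-furo[3,2-c][1,2]dioxin-6(4H)-one (drawn as the axial-OMe anomer; both anomers give 22) | C/C(=C\Cc1ccccc1)CCC[C@H](C)C[C@]1(OC)C[C@@]2(C)OC(=O)C[C@H]2OO1 | intermediate
22 | bicyclic peroxycarbenium triflate (C6=O+) | C/C(=C\Cc1ccccc1)CCC[C@H](C)CC=1C[C@@]2(C)OC(=O)C[C@H]2O[O+]=1.[O-]S(=O)(=O)C(F)(F)F | intermediate
23 | plakortolide G, (3R,4aR,7aR)-3-[(2S,6E)-2,6-dimethyl-8-phenyloct-6-en-1-yl]-3,4a-dimethyltetrahydro-3H-furo[3,2-c][1,2]dioxin-6(4H)-one | C/C(=C\Cc1ccccc1)CCC[C@H](C)C[C@]1(C)C[C@@]2(C)OC(=O)C[C@H]2OO1 | target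

**Step count**
Total step count: 8.
Longest linear sequence: 6 (steps 1, 2, 3, 6, 7, 8).

**The three steps most likely to fail**

**Step 5.**
- Risks: the enol lactone is a weak nucleophile. The facial control of the auxiliary on a trisubstituted enol ester is untested. Hydrolysis of the iminium salt could trigger β-elimination of the carboxylate.
- Fallback: it sets out from 13 and comes back at 16, and it replaces auxiliary control by a racemic cycloaddition and an enzymatic resolution. 13 takes up dichloroketene (Cl3CCOCl, Zn–Cu, Et2O, reflux) to give racemic 7,7-dichloro-1-methyl-2-oxabicyclo[3.2.0]heptane-3,6-dione F1. Zn dust in MeOH/NH4Cl removes both chlorines to give racemic 1-methyl-2-oxabicyclo[3.2.0]heptane-3,6-dione F2. A ketoreductase chosen from a screening kit (NADP+, iPrOH, pH 7 buffer, 30 °C) reduces only the (1S,5S) enantiomer to (1S,5R,6R)-6-hydroxy-1-methyl-2-oxabicyclo[3.2.0]heptan-3-one F3. The untouched 16 is separated by chromatography, with a ceiling of 50 %.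

**Step 7.**
- Risks: the alcohol is tertiary and the C3 radical carries no stabilising group. O2 capture at C3 is not face-selective, and only the cis hydroperoxide closes. The allylic and benzylic C14–H2 may autoxidise.
- Fallback: it sets out from 18 and comes back at 21. The ring is opened without oxygen capture and the peroxide is brought in by ionic chemistry. Mn(OAc)3·2H2O and Cu(OAc)2 in MeCN/AcOH under argon cause the same β-scission, but Cu(OAc)2 oxidises the C3 radical to the alkene. This gives (5R)-5-[(4S,8E)-4,8-dimethyl-2-oxo-10-phenyldec-8-en-1-yl]-5-methylfuran-2(5H)-one F4. Urea·H2O2 and Sc(OTf)3 (10 mol %) in MeOH turn the ketone into the methoxy hydroperoxide (5R)-5-[(4S,8E)-2-hydroperoxy-2-methoxy-4,8-dimethyl-10-phenyldec-8-en-1-yl]-5-methylfuran-2(5H)-one F5. Et2NH in CF3CH2OH then closes ring B by intramolecular oxa-Michael addition to the butenolide, necessarily cis-fused, to give 21.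

**Step 8 (the new step).**
- Risks: Hock-type O–O heterolysis of the cation, proton loss to an enol peroxide, or attack of Me3Al on the O–O bond.
- Fallback: it uses only known chemistry, sets out from 18 by way of the keto-butenolide F4 made as above, and comes back at 23. It gives up control at C6. Zn/CH2Br2/TiCl4 in THF/CH2Cl2 methylenates the ketone selectively to (5R)-5-[(4S,8E)-4,8-dimethyl-2-methylidene-10-phenyldec-8-en-1-yl]-5-methylfuran-2(5H)-one F6. Co(thd)2, O2 and Et3SiH in ClCH2CH2Cl (Mukaiyama–Isayama peroxidation, faster on the 1,1-disubstituted alkene) give the triethylsilyl peroxide (5R)-5-methyl-5-[(4S,8E)-2,4,8-trimethyl-10-phenyl-2-(triethylsilylperoxy)dec-8-en-1-yl]furan-2(5H)-one F7 as a 1:1 mixture at C6. HF·pyridine frees the hydroperoxide (5R)-5-[(4S,8E)-2-hydroperoxy-2,4,8-trimethyl-10-phenyldec-8-en-1-yl]-5-methylfuran-2(5H)-one F8. Et2NH in CF3CH2OH closes both epimers by oxa-Michael addition, and 23 is separated by HPLC from 6-epi-plakortolide G F9.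

**Further compounds**
F1 | step 5 | racemic 7,7-dichloro-1-methyl-2-oxabicyclo[3.2.0]heptane-3,6-dione (both enantiomers written) | O=C1C(Cl)(Cl)[C@@]2(C)OC(=O)C[C@H]21.O=C1C(Cl)(Cl)[C@]2(C)OC(=O)C[C@@H]21
F2 | step 5 | racemic 1-methyl-2-oxabicyclo[3.2.0]heptane-3,6-dione (16 and its enantiomer) | O=C1C[C@@]2(C)OC(=O)C[C@H]21.O=C1C[C@]2(C)OC(=O)C[C@@H]21
F3 | step 5 | (1S,5R,6R)-6-hydroxy-1-methyl-2-oxabicyclo[3.2.0]heptan-3-one | O[C@@H]1C[C@]2(C)OC(=O)C[C@@H]21
F4 | step 7 | (5R)-5-[(4S,8E)-4,8-dimethyl-2-oxo-10-phenyldec-8-en-1-yl]-5-methylfuran-2(5H)-one | C/C(=C\Cc1ccccc1)CCC[C@H](C)CC(=O)C[C@@]1(C)OC(=O)C=C1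
F5 | step 7 | (5R)-5-[(4S,8E)-2-hydroperoxy-2-methoxy-4,8-dimethyl-10-phenyldec-8-en-1-yl]-5-methylfuran-2(5H)-one (both epimers at the peroxyketal carbon) | C/C(=C\Cc1ccccc1)CCC[C@H](C)CC(OC)(OO)C[C@@]1(C)OC(=O)C=C1
F6 | step 8 | (5R)-5-[(4S,8E)-4,8-dimethyl-2-methylidene-10-phenyldec-8-en-1-yl]-5-methylfuran-2(5H)-one | C/C(=C\Cc1ccccc1)CCC[C@H](C)CC(=C)C[C@@]1(C)OC(=O)C=C1
F7 | step 8 | (5R)-5-methyl-5-[(4S,8E)-2,4,8-trimethyl-10-phenyl-2-(triethylsilylperoxy)dec-8-en-1-yl]furan-2(5H)-one (both C6 epimers) | C/C(=C\Cc1ccccc1)CCC[C@H](C)CC(C)(OO[Si](CC)(CC)CC)C[C@@]1(C)OC(=O)C=C1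
F8 | step 8 | (5R)-5-[(4S,8E)-2-hydroperoxy-2,4,8-trimethyl-10-phenyldec-8-en-1-yl]-5-methylfuran-2(5H)-one (both C6 epimers) | C/C(=C\Cc1ccccc1)CCC[C@H](C)CC(C)(OO)C[C@@]1(C)OC(=O)C=C1
F9 | step 8 | 6-epi-plakortolide G, the (3S,4aR,7aR) epimer of 23 | C/C(=C\Cc1ccccc1)CCC[C@H](C)C[C@@]1(C)C[C@@]2(C)OC(=O)C[C@H]2OO1
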